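## Retrosynthetic overview

1. Target 20 is a (2S)-flavanone. Rings A and B are bought as benzenes with their oxygen pattern; ring C (O1, C2, C3, C4, C4a, C8a) is the only ring to be made and C2 is its only stereocentre.
2. Enabling feature: C2 is a benzylic, O1-bearing CH next to the C3 methylene, and C4 is a ketone carbon on ring A ortho to O1 (at C8a). Moving the C2 hydrogen back to C4 opens ring C to a formyl group on C4a and a 1-arylvinyl ether (C2=C3) on O1, the achiral alkene-hydroacylation substrate 18.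
3. Key disconnection C3–C4: a rhodium-catalysed enantioselective 6-endo hydroacylation of 18 closes ring C and sets C2 in one step; the two MOM ethers are then removed.
4. Enol ether 18 comes from Petasis methylenation of aryl ester 15 (phenol 9 + acid 14), with the formyl carbon carried as CH2OTBS.
5. Phenol 9 comes from 2,4,6-trihydroxybenzaldehyde (bis-MOM ether, O-1,1-dimethylallyl ether, aromatic Claisen rearrangement that puts the prenyl group on the future C8); acid 14 comes from a Negishi coupling.

Key step: step 13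

Assumption: the bisphosphine enantiomer used in step 13 is the one that delivers the (2S) product; the sense of induction has to be confirmed on 19.

## Route

Step 1
Reactants: 1 2,4,6-trihydroxybenzaldehyde
Product: 2 2-hydroxy-4,6-bis(methoxymethoxy)benzaldehyde
Conditions: MOMCl (2.2 equiv), i-Pr2NEt, CH2Cl2, 0 °C to rt
Reagents that add atoms: chloromethyl methyl ether (MOMCl), COCCl
Why: Williamson-type acetal ether formation should cap the para hydroxyl and one ortho hydroxyl and stop there, because the last hydroxyl is held in a strong hydrogen bond to the formyl oxygen.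

Step 2
Reactants: 3 2-methylbut-3-en-2-ol
Product: 5 tert-butyl 2-methylbut-3-en-2-yl carbonate, via lithium 2-methylbut-3-en-2-olate 4 (not isolated)
Conditions: n-BuLi, THF, −78 °C; then Boc2O, −78 °C to rt
Reagents that add atoms: di-tert-butyl dicarbonate (Boc2O), CC(C)(C)OC(=O)OC(=O)OC(C)(C)C
Why: Acylation of the lithium alkoxide by the dicarbonate is the standard way to a tertiary allyl carbonate.

Step 3
Reactants: 2 2-hydroxy-4,6-bis(methoxymethoxy)benzaldehyde; 5 tert-butyl 2-methylbut-3-en-2-yl carbonate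
Product: 6 2-[(2-methylbut-3-en-2-yl)oxy]-4,6-bis(methoxymethoxy)benzaldehyde
Conditions: Pd(PPh3)4 (3 mol %), THF, 0 °C
Reagents that add atoms: none
Why: In this Tsuji–Trost decarboxylative O-allylation zerovalent palladium ionises the carbonate, the released tert-butoxide deprotonates the chelated phenol, and the phenoxide should attack the more substituted terminus of the 1,1-dimethylallyl palladium complex under kinetic control to give the tertiary ether.

Step 4
Reactants: 6 2-[(2-methylbut-3-en-2-yl)oxy]-4,6-bis(methoxymethoxy)benzaldehyde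
Product: 7 {2-[(2-methylbut-3-en-2-yl)oxy]-4,6-bis(methoxymethoxy)phenyl}methanol
Conditions: NaBH4, MeOH/THF, 0 °C; neutral aqueous work-up
Reagents that add atoms: none
Why: Borohydride reduction of the aldehyde masks the formyl carbon at the alcohol level so that it survives the later ester methylenation; the ethers and the alkene are inert.

Step 5
Reactants: 7 {2-[(2-methylbut-3-en-2-yl)oxy]-4,6-bis(methoxymethoxy)phenyl}methanol
Product: 8 tert-butyl({2-[(2-methylbut-3-en-2-yl)oxy]-4,6-bis(methoxymethoxy)phenyl}methoxy)dimethylsilane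
Conditions: TBSCl, imidazole, DMF, 0 °C to rt
Reagents that add atoms: tert-butyldimethylsilyl chloride (TBSCl), CC(C)(C)[Si](C)(C)Cl
Why: Silylation of the primary alcohol under buffered conditions protects the acid-sensitive electron-rich benzylic alcohol.

Step 6
Reactants: 8 tert-butyl({2-[(2-methylbut-3-en-2-yl)oxy]-4,6-bis(methoxymethoxy)phenyl}methoxy)dimethylsilane
Product: 9 2-{[(tert-butyldimethylsilyl)oxy]methyl}-3,5-bis(methoxymethoxy)-6-(3-methylbut-2-en-1-yl)phenol
Conditions: PhMe, N,N-diethylaniline (1 equiv), 100 °C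
Reagents that add atoms: none
Why: The aromatic Claisen [3,3] rearrangement of the 1,1-dimethylallyl ether should deliver the allyl terminus to the only unsubstituted ortho carbon and give, after tautomerisation, the prenyl phenol with the free OH flanked by the prenyl and CH2OTBS groups.

Step 7
Reactants: 10 methyl 3-bromo-4-methoxybenzoate; 11 4-bromo-2-methylbut-1-ene
Product: 13 methyl 4-methoxy-3-(3-methylbut-3-en-1-yl)benzoate, via (3-methylbut-3-en-1-yl)zinc bromide 12 (not isolated)
Conditions: 11, Zn dust, LiCl, THF, 40 °C; then 10, Pd(OAc)2 (2 mol %), SPhos (4 mol %), THF, rt to 40 °C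
Reagents that add atoms: none
Why: Zinc insertion into the primary bromide followed by Negishi sp2–sp3 coupling tolerates the ester, and the primary homoallyl zinc reagent should couple without beta-hydride loss under the biarylphosphine catalyst.

Step 8
Reactants: 13 methyl 4-methoxy-3-(3-methylbut-3-en-1-yl)benzoate
Product: 14 4-methoxy-3-(3-methylbut-3-en-1-yl)benzoic acid
Conditions: LiOH, THF/MeOH/H2O, 40 °C; then 1 M HCl to pH 3, 0 °C
Reagents that add atoms: lithium hydroxide, [Li+].[OH-]
Why: Saponification of the methyl ester leaves the remote alkene untouched, and cold dilute acid in the work-up is too weak to hydrate it.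

Step 9
Reactants: 9 2-{[(tert-butyldimethylsilyl)oxy]methyl}-3,5-bis(methoxymethoxy)-6-(3-methylbut-2-en-1-yl)phenol; 14 4-methoxy-3-(3-methylbut-3-en-1-yl)benzoic acid
Product: 15 2-{[(tert-butyldimethylsilyl)oxy]methyl}-3,5-bis(methoxymethoxy)-6-(3-methylbut-2-en-1-yl)phenyl 4-methoxy-3-(3-methylbut-3-en-1-yl)benzoate
Conditions: DIC, DMAP (0.2 equiv), CH2Cl2, rt
Reagents that add atoms: none
Why: Steglich esterification through the acylpyridinium ion should acylate the hindered phenol without generating HCl, which would threaten the 1,1-disubstituted alkene and the acetals.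

Step 10
Reactants: 15 2-{[(tert-butyldimethylsilyl)oxy]methyl}-3,5-bis(methoxymethoxy)-6-(3-methylbut-2-en-1-yl)phenyl 4-methoxy-3-(3-methylbut-3-en-1-yl)benzoate
Product: 16 tert-butyl{[2-({1-[4-methoxy-3-(3-methylbut-3-en-1-yl)phenyl]ethenyl}oxy)-4,6-bis(methoxymethoxy)-3-(3-methylbut-2-en-1-yl)phenyl]methoxy}dimethylsilane
Conditions: Cp2TiMe2 (2.5 equiv), PhMe, 70 °C, dark; chromatography on Et3N-deactivated silica
Reagents that add atoms: dimethyltitanocene (Cp2TiMe2), C[Ti+2]C.c1cc[cH-]c1.c1cc[cH-]c1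
Why: Petasis methylenation, through titanocene methylidene and an oxatitanacyclobutane, converts aryl esters into 1-arylvinyl aryl ethers; the silyl ether, the acetals and the two unstrained alkenes should not be changed.

Step 11
Reactants: 16 tert-butyl{[2-({1-[4-methoxy-3-(3-methylbut-3-en-1-yl)phenyl]ethenyl}oxy)-4,6-bis(methoxymethoxy)-3-(3-methylbut-2-en-1-yl)phenyl]methoxy}dimethylsilane
Product: 17 [2-({1-[4-methoxy-3-(3-methylbut-3-en-1-yl)phenyl]ethenyl}oxy)-4,6-bis(methoxymethoxy)-3-(3-methylbut-2-en-1-yl)phenyl]methanol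
Conditions: Bu4NF (1.1 equiv), THF, 0 °C; neutral work-up
Reagents that add atoms: none
Why: Fluoride cleaves only the silyl ether; the basic medium keeps the acid-labile enol ether and the MOM ethers intact.

Step 12
Reactants: 17 [2-({1-[4-methoxy-3-(3-methylbut-3-en-1-yl)phenyl]ethenyl}oxy)-4,6-bis(methoxymethoxy)-3-(3-methylbut-2-en-1-yl)phenyl]methanol
Product: 18 2-({1-[4-methoxy-3-(3-methylbut-3-en-1-yl)phenyl]ethenyl}oxy)-4,6-bis(methoxymethoxy)-3-(3-methylbut-2-en-1-yl)benzaldehyde
Conditions: activated MnO2, CH2Cl2, rt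
Reagents that add atoms: none
Why: Neutral, heterogeneous benzylic oxidation with MnO2 stops at the aldehyde and avoids the acid that would hydrolyse the enol ether.

Step 13
Reactants: 18 2-({1-[4-methoxy-3-(3-methylbut-3-en-1-yl)phenyl]ethenyl}oxy)-4,6-bis(methoxymethoxy)-3-(3-methylbut-2-en-1-yl)benzaldehyde
Product: 19 (2S)-2-[4-methoxy-3-(3-methylbut-3-en-1-yl)phenyl]-5,7-bis(methoxymethoxy)-8-(3-methylbut-2-en-1-yl)-2,3-dihydro-4H-chromen-4-one
Conditions: [Rh(cod)Cl]2 (2.5 mol %), DTBM-SEGPHOS (5.5 mol %, the enantiomer that gives the (2S) ketone), NaB[3,5-(CF3)2C6H3]4 (5 mol %), degassed 1,4-dioxane, 60 °C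
Reagents that add atoms: none
Why: Proposed new method: a cationic monovalent rhodium bisphosphine complex should add oxidatively into the formyl C–H bond of 18, the tethered 1,1-disubstituted enol ether should insert into Rh–H with the hydride going to the internal carbon (future C2), and C–C reductive elimination from the seven-membered acyl alkyl rhodacycle should form the C3–C4 bond. The closest known reaction type is the rhodium/chiral bisphosphine-catalysed endo- and enantioselective intramolecular hydroacylation of 1,1-disubstituted alkenes in 2-(1-arylvinyl)benzaldehydes (to 3-arylindanones) and in ortho-(2-substituted allyl)benzaldehydes (to 3-substituted tetralones); an O-linked aryl 1-arylvinyl ether has not been shown as the alkene partner. Ring C closes in the 6-endo-trig (anti-Markovnikov) mode. The C2 stereocentre is created when hydride is delivered to one enantiotopic face of the C2=C3 bond and is under catalyst control by the axially chiral ligand, since the substrate has no stereocentre. The step needs endo over exo closure, which the 1,1-disubstitution secures because the exo path would require a tertiary alpha-aryl-alpha-aryloxy alkyl rhodium and a quaternary centre in a five-membered benzofuranone, and it needs chemoselectivity over the prenyl and isopentenyl double bonds, which the short O1 tether between the formyl group and the enol ether secures. The enol ether has no allylic hydrogen, so the double-bond migration that competes in allyl substrates cannot occur at the reacting alkene.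

Step 14
Reactants: 19 (2S)-2-[4-methoxy-3-(3-methylbut-3-en-1-yl)phenyl]-5,7-bis(methoxymethoxy)-8-(3-methylbut-2-en-1-yl)-2,3-dihydro-4H-chromen-4-one
Product: 20 (2S)-5,7-dihydroxy-2-[4-methoxy-3-(3-methylbut-3-en-1-yl)phenyl]-8-(3-methylbut-2-en-1-yl)-2,3-dihydro-4H-chromen-4-one (CNP0286775.1)
Conditions: HCl (1.5 M) in MeOH/H2O 9:1, 40 °C, stopped as soon as 19 is consumed
Reagents that add atoms: none
Why: Acid-catalysed transacetalisation to methanol removes aryl MOM ethers under conditions that prenylated phenols normally survive, and the absence of base avoids the retro-oxa-Michael opening that would racemise C2.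

## Compound list

1 | 2,4,6-trihydroxybenzaldehyde | O=Cc1c(O)cc(O)cc1O | starting material
2 | 2-hydroxy-4,6-bis(methoxymethoxy)benzaldehyde | O=Cc1c(O)cc(OCOC)cc1OCOC | intermediate
3 | 2-methylbut-3-en-2-ol | C=CC(C)(C)O | starting material
4 | lithium 2-methylbut-3-en-2-olate | [Li+].[O-]C(C)(C)C=C | intermediate
5 | tert-butyl 2-methylbut-3-en-2-yl carbonate | C=CC(C)(C)OC(=O)OC(C)(C)C | intermediate
6 | 2-[(2-methylbut-3-en-2-yl)oxy]-4,6-bis(methoxymethoxy)benzaldehyde | O=Cc1c(OC(C)(C)C=C)cc(OCOC)cc1OCOC | intermediate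
7 | {2-[(2-methylbut-3-en-2-yl)oxy]-4,6-bis(methoxymethoxy)phenyl}methanol | OCc1c(OC(C)(C)C=C)cc(OCOC)cc1OCOC | intermediate
8 | tert-butyl({2-[(2-methylbut-3-en-2-yl)oxy]-4,6-bis(methoxymethoxy)phenyl}methoxy)dimethylsilane | CC(C)(C)[Si](C)(C)OCc1c(OC(C)(C)C=C)cc(OCOC)cc1OCOC | intermediate
9 | 2-{[(tert-butyldimethylsilyl)oxy]methyl}-3,5-bis(methoxymethoxy)-6-(3-methylbut-2-en-1-yl)phenol | CC(C)(C)[Si](C)(C)OCc1c(O)c(CC=C(C)C)c(OCOC)cc1OCOC | intermediate
10 | methyl 3-bromo-4-methoxybenzoate | COC(=O)c1ccc(OC)c(Br)c1 | starting material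
11 | 4-bromo-2-methylbut-1-ene | C=C(C)CCBr | starting material
12 | (3-methylbut-3-en-1-yl)zinc bromide | C=C(C)CC[Zn]Br | intermediate
13 | methyl 4-methoxy-3-(3-methylbut-3-en-1-yl)benzoate | COC(=O)c1ccc(OC)c(CCC(C)=C)c1 | intermediate
14 | 4-methoxy-3-(3-methylbut-3-en-1-yl)benzoic acid | OC(=O)c1ccc(OC)c(CCC(C)=C)c1 | intermediate
15 | 2-{[(tert-butyldimethylsilyl)oxy]methyl}-3,5-bis(methoxymethoxy)-6-(3-methylbut-2-en-1-yl)phenyl 4-methoxy-3-(3-methylbut-3-en-1-yl)benzoate | CC(C)(C)[Si](C)(C)OCc1c(OC(=O)c2ccc(OC)c(CCC(C)=C)c2)c(CC=C(C)C)c(OCOC)cc1OCOC | intermediate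
16 | tert-butyl{[2-({1-[4-methoxy-3-(3-methylbut-3-en-1-yl)phenyl]ethenyl}oxy)-4,6-bis(methoxymethoxy)-3-(3-methylbut-2-en-1-yl)phenyl]methoxy}dimethylsilane | CC(C)(C)[Si](C)(C)OCc1c(OC(=C)c2ccc(OC)c(CCC(C)=C)c2)c(CC=C(C)C)c(OCOC)cc1OCOC | intermediate
17 | [2-({1-[4-methoxy-3-(3-methylbut-3-en-1-yl)phenyl]ethenyl}oxy)-4,6-bis(methoxymethoxy)-3-(3-methylbut-2-en-1-yl)phenyl]methanol | OCc1c(OC(=C)c2ccc(OC)c(CCC(C)=C)c2)c(CC=C(C)C)c(OCOC)cc1OCOC | intermediate
18 | 2-({1-[4-methoxy-3-(3-methylbut-3-en-1-yl)phenyl]ethenyl}oxy)-4,6-bis(methoxymethoxy)-3-(3-methylbut-2-en-1-yl)benzaldehyde | O=Cc1c(OC(=C)c2ccc(OC)c(CCC(C)=C)c2)c(CC=C(C)C)c(OCOC)cc1OCOC | intermediate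
19 | (2S)-2-[4-methoxy-3-(3-methylbut-3-en-1-yl)phenyl]-5,7-bis(methoxymethoxy)-8-(3-methylbut-2-en-1-yl)-2,3-dihydro-4H-chromen-4-one | C=C(C)CCc1cc([C@@H]2CC(=O)c3c(OCOC)cc(OCOC)c(CC=C(C)C)c3O2)ccc1OC | intermediate
20 | (2S)-5,7-dihydroxy-2-[4-methoxy-3-(3-methylbut-3-en-1-yl)phenyl]-8-(3-methylbut-2-en-1-yl)-2,3-dihydro-4H-chromen-4-one | C=C(C)CCc1cc([C@@H]2CC(=O)c3c(O)cc(O)c(CC=C(C)C)c3O2)ccc1OC | target

## Step count and risks

Total step count: 14. Longest linear sequence: 11 steps (steps 1, 3, 4, 5, 6, 9, 10, 11, 12, 13, 14, from 1 to 20).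

**Step 13 (most likely to fail).** The acyl rhodium hydride may lose CO before the alkene inserts. The alkyl rhodium intermediate may eliminate the beta-aryloxy group. The cationic metal may act as a Lewis acid and trigger an ene-type attack of the enol ether on the aldehyde. Reversible Rh–H insertion may move the terminal double bond of the ring B side chain. Facial selectivity may be poor.

Fallback (known chemistry; sets out from 6 and 13, comes back at 19, and builds ring C through the O1–C2 bond instead): 6 is heated (PhMe, 100 °C) so that the Claisen rearrangement gives 2-hydroxy-4,6-bis(methoxymethoxy)-3-(3-methylbut-2-en-1-yl)benzaldehyde F1. MeMgBr (2.2 equiv, THF, 0 °C) should give 1-[2-hydroxy-4,6-bis(methoxymethoxy)-3-(3-methylbut-2-en-1-yl)phenyl]ethan-1-ol F2, and MnO2 (CH2Cl2, rt) should give 1-[2-hydroxy-4,6-bis(methoxymethoxy)-3-(3-methylbut-2-en-1-yl)phenyl]ethan-1-one F3. Ester 13 is reduced with i-Bu2AlH (CH2Cl2, −78 °C) to [4-methoxy-3-(3-methylbut-3-en-1-yl)phenyl]methanol F4, which MnO2 oxidises to 4-methoxy-3-(3-methylbut-3-en-1-yl)benzaldehyde F5. Claisen–Schmidt condensation of F3 with F5 (KOH, EtOH, rt) should give (E)-1-[2-hydroxy-4,6-bis(methoxymethoxy)-3-(3-methylbut-2-en-1-yl)phenyl]-3-[4-methoxy-3-(3-methylbut-3-en-1-yl)phenyl]prop-2-en-1-one F6. NaOAc in refluxing EtOH should close it by oxa-Michael addition to racemic 2-[4-methoxy-3-(3-methylbut-3-en-1-yl)phenyl]-5,7-bis(methoxymethoxy)-8-(3-methylbut-2-en-1-yl)-2,3-dihydro-4H-chromen-4-one F7. Kinetic resolution by Noyori-type transfer hydrogenation (RuCl(p-cymene)[(R,R)-TsDPEN], HCO2H/Et3N, EtOAc, rt; the catalyst antipode is taken if the (2S) ketone turns out to be the faster one) should reduce the (2R) ketone to (2R,4R)-2-[4-methoxy-3-(3-methylbut-3-en-1-yl)phenyl]-5,7-bis(methoxymethoxy)-8-(3-methylbut-2-en-1-yl)-3,4-dihydro-2H-chromen-4-ol F8 and leave 19, which is separated by chromatography.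

**Step 3.** The phenoxide may attack the unsubstituted allyl terminus, or the tertiary ether may equilibrate to the linear prenyl ether through re-ionisation. The chelated phenol may react slowly. The product may begin to rearrange before it is reduced.

Fallback (sets out from 2, comes back at 6): copper-catalysed propargylation of 2 with 3-chloro-3-methylbut-1-yne (CuCl2·2H2O cat., DBU, MeCN, 0 °C), which proceeds through a copper allenylidene and can only give the tertiary ether, should give 2-[(2-methylbut-3-yn-2-yl)oxy]-4,6-bis(methoxymethoxy)benzaldehyde F9. Lindlar semihydrogenation (H2 1 atm, Pd/CaCO3 poisoned with Pb(OAc)2, quinoline, EtOAc, rt) should then give 6.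

**Step 14.** Protonation of the 1,1-disubstituted alkene may lead to methanol addition or double-bond migration. The C7 hydroxyl may cyclise onto the C8 prenyl group. Ring opening and reclosure at C2 may erode the enantiomeric purity.

Fallback (sets out from 19, comes back at 20; no Brønsted acid): silyl transfer with TMSOTf and 2,2'-bipyridyl (CH2Cl2, 0 °C), in which the bipyridyl nitrogen takes up the methoxymethyl group, should give (2S)-2-[4-methoxy-3-(3-methylbut-3-en-1-yl)phenyl]-8-(3-methylbut-2-en-1-yl)-5,7-bis[(trimethylsilyl)oxy]-2,3-dihydro-4H-chromen-4-one F10. Hydrolysis with H2O/THF at rt should then give 20.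

Further compounds
F1 | step 13 | 2-hydroxy-4,6-bis(methoxymethoxy)-3-(3-methylbut-2-en-1-yl)benzaldehyde | O=Cc1c(O)c(CC=C(C)C)c(OCOC)cc1OCOC
F2 | step 13 | 1-[2-hydroxy-4,6-bis(methoxymethoxy)-3-(3-methylbut-2-en-1-yl)phenyl]ethan-1-ol | CC(O)c1c(O)c(CC=C(C)C)c(OCOC)cc1OCOC
F3 | step 13 | 1-[2-hydroxy-4,6-bis(methoxymethoxy)-3-(3-methylbut-2-en-1-yl)phenyl]ethan-1-one | CC(=O)c1c(O)c(CC=C(C)C)c(OCOC)cc1OCOC
F4 | step 13 | [4-methoxy-3-(3-methylbut-3-en-1-yl)phenyl]methanol | OCc1ccc(OC)c(CCC(C)=C)c1
F5 | step 13 | 4-methoxy-3-(3-methylbut-3-en-1-yl)benzaldehyde | O=Cc1ccc(OC)c(CCC(C)=C)c1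
F6 | step 13 | (E)-1-[2-hydroxy-4,6-bis(methoxymethoxy)-3-(3-methylbut-2-en-1-yl)phenyl]-3-[4-methoxy-3-(3-methylbut-3-en-1-yl)phenyl]prop-2-en-1-one | C=C(C)CCc1cc(/C=C/C(=O)c2c(O)c(CC=C(C)C)c(OCOC)cc2OCOC)ccc1OC
F7 | step 13 | racemic 2-[4-methoxy-3-(3-methylbut-3-en-1-yl)phenyl]-5,7-bis(methoxymethoxy)-8-(3-methylbut-2-en-1-yl)-2,3-dihydro-4H-chromen-4-one | C=C(C)CCc1cc(C2CC(=O)c3c(OCOC)cc(OCOC)c(CC=C(C)C)c3O2)ccc1OC
F8 | step 13 | (2R,4R)-2-[4-methoxy-3-(3-methylbut-3-en-1-yl)phenyl]-5,7-bis(methoxymethoxy)-8-(3-methylbut-2-en-1-yl)-3,4-dihydro-2H-chromen-4-ol | C=C(C)CCc1cc([C@H]2C[C@@H](O)c3c(OCOC)cc(OCOC)c(CC=C(C)C)c3O2)ccc1OC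
F9 | step 3 | 2-[(2-methylbut-3-yn-2-yl)oxy]-4,6-bis(methoxymethoxy)benzaldehyde | O=Cc1c(OC(C)(C)C#C)cc(OCOC)cc1OCOC
F10 | step 14 | (2S)-2-[4-methoxy-3-(3-methylbut-3-en-1-yl)phenyl]-8-(3-methylbut-2-en-1-yl)-5,7-bis[(trimethylsilyl)oxy]-2,3-dihydro-4H-chromen-4-one | C=C(C)CCc1cc([C@@H]2CC(=O)c3c(O[Si](C)(C)C)cc(O[Si](C)(C)C)c(CC=C(C)C)c3O2)ccc1OC
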